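**Plan**

1. Retrosynthesis: the homoallylic pair C6–OH / C10=C18 is closed back to a C6–O–C10 ether carrying C18–I (reductive opening, last step). The cyclopentene is cut at C1–C2 and C4–C5 (Pauson–Khand, then epoxide/Wharton transposition), the side chain at C7–C11 and C13–C14, and the oxabicycle at C6–C7 and C9–C10 ((4+3) of a furan with an oxyallyl cation).
2. Enabling feature: in the seven-membered ring the carbinol carbon C6 and the methylidene carbon C10 are 1,4-related, and the C6 oxygen, the cyclopentene (at C1/C5) and the C7 side chain all lie on one face. A temporary C6–O–C10 bridge therefore turns the ring into an 8-oxabicyclo[3.2.1]octane, made from furfuryl alcohol (C6, C5, C1, C10, C18 and the oxygen) and a three-carbon oxyallyl unit (C7–C8–C9), in which every later bond is made on the exo face.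
3. Forward order: seven-membered ring first ((4+3)), then the side chain on C7, then the five-membered ring (exo Pauson–Khand), then the C4 carbinol; last, the bridge is cut to release C6–OH and C10=C18.
4. Stereochemistry: absolute sense and C6 from the Cu–bis(oxazoline) (4+3); C7, C1 and C5 from exo attack on the bicycle; C11 from the imidazolidinone catalyst; C13 from the amino-alcohol/zinc catalyst; C4 from convex-face epoxidation.

Key step: step 2

Locants: target numbering is used in the Why lines (C1/C5 ring-fusion CH with C1 next to C10; C2=C3; C4(Me)(OH); C6(OH); C7 bearing the chain; C8, C9; C10=C18H2; chain C11(Me)–C12–C13(OAc)–C14=C15Me2). Bicyclic intermediates are named as 8-oxabicyclo[3.2.1]octanes, whose positions 1, 2, 3, 4, 5, 6, 7 are target C10, C9, C8, C7, C6, C5, C1.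

Assumption: the ligand enantiomer in step 2 is chosen so that 5 is formed as drawn. The sense of induction of the other two chiral catalysts (steps 4, 5) is assigned from their accepted models; if either step gives the opposite sense, the enantiomeric catalyst is used.

**Step 1**
Reactants: 1 furfuryl alcohol
Product: 2 tert-butyl(furan-2-ylmethoxy)dimethylsilane
Conditions: TBSCl, imidazole, DMF, 0 °C → rt
Reagents that add atoms: tert-butyldimethylsilyl chloride, CC(C)(C)[Si](C)(C)Cl
Why: Standard silylation of a primary alcohol masks the hydroxyl that is kept as the handle on C18; no stereocentre is formed.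

**Step 2**
Reactants: 2 tert-butyl(furan-2-ylmethoxy)dimethylsilane (3 equiv); 3 3-(propa-1,2-dien-1-yl)-1,3-oxazolidin-2-one
Product: 5 (1S,2R,5S)-1-{[tert-butyl(dimethyl)silyl]oxymethyl}-2-endo-(2-oxo-1,3-oxazolidin-3-yl)-8-oxabicyclo[3.2.1]oct-6-en-3-one, via oxyallyl cation 4 (not isolated)
Conditions: DMDO (acetone solution, slow addition), Cu(OTf)2 (25 mol %), Ph-box (30 mol %; the antipode that gives the (1S,2R,5S)-cycloadduct), AgSbF6, 4 Å MS, CH2Cl2, −78 °C
Reagents that add atoms: dimethyldioxirane, CC1(C)OO1
Why: DMDO epoxidises the electron-rich allenamide 3 and the allene oxide opens to the nitrogen-stabilised oxyallyl cation 4, held by the chiral Cu(II)–bis(oxazoline) through the oxyallyl oxygen and the oxazolidinone carbonyl; the closest known reaction type is the catalytic asymmetric (4+3) cycloaddition of allenamide-derived oxyallyl cations with furans. The seven-membered carbocycle C6–C7–C8–C9–C10–C1–C5 closes by suprafacial bonding of both oxyallyl termini to the two furan α-carbons (4π + 2π electrons), and the furan oxygen becomes the C6–O–C10 bridge. The bridgeheads C6 and C10 are necessarily cis, C9 carries nitrogen endo from the compact transition state, and the absolute sense comes from the face of the chelated cation that the ligand leaves open. The step needs regioselectivity (nitrogen-bearing terminus to the substituted furan carbon), which follows from asynchronous bonding of the more electrophilic CH2 terminus to the more nucleophilic unsubstituted α-carbon of the 2-alkylfuran. This places nitrogen at C9, so that C7 is the only unhindered enolisable position, and the product already holds the seven-membered ring, the C6–O bond in its final configuration and C18 with its oxygen handle.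

**Step 3**
Reactants: 5 cycloadduct
Product: 6 C3=C4 trimethylsilyl enol ether of 5 (3-trimethylsilyloxy-8-oxabicyclo[3.2.1]octa-3,6-diene; stereocentres as in 5)
Conditions: LDA, TMSCl (in situ), THF, −78 °C
Reagents that add atoms: chlorotrimethylsilane, C[Si](C)(C)Cl
Why: Kinetic enolate formation with in situ silylation: LDA should remove the exo-axial hydrogen of the unhindered C7 methylene rather than the tertiary C9–H, which is shielded by the quaternary bridgehead and the oxazolidinone.

**Step 4**
Reactants: 6 silyl enol ether; 7 (E)-but-2-enal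
Product: 8 4-exo-[(2R)-4-oxobutan-2-yl] derivative of 5 (chain on ring position 4 syn to O-8)
Conditions: (2S,5S)-5-benzyl-2-tert-butyl-3-methylimidazolidin-4-one·TFA (20 mol %), CH2Cl2/H2O, −40 °C
Reagents that add atoms: none
Why: Iminium-catalysed Mukaiyama–Michael addition: the imidazolidinone shields one face of the (E)-iminium ion of 7 and should set C11 as R (the same facial sense as its other β-additions to crotonaldehyde), while 6 can only react on its exo face, syn to O-8 and anti to the etheno bridge, which sets C7.

**Step 5**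
Reactants: 8 keto aldehyde; 9 (2-methylprop-1-en-1-yl)magnesium bromide
Product: 11 4-exo-[(2R,4R)-4-acetoxy-6-methylhept-5-en-2-yl] derivative of 5, via zinc alkoxide 10 (not isolated)
Conditions: 9, ZnCl2, THF/toluene, then 1,4-dioxane (removes MgX2); (−)-MIB (10 mol %), 8, toluene, −20 → 0 °C; then Ac2O, rt
Reagents that add atoms: acetic anhydride, CC(=O)OC(C)=O
Why: Amino-alcohol-catalysed addition of a dialkenylzinc to an aldehyde (Si-face delivery with (−)-MIB should give 13R by reagent control), chemoselective for the aldehyde over the hindered ketone; the zinc alkoxide is acetylated in the same flask.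

**Step 6**
Reactants: 11 α-oxazolidinonyl ketone
Product: 12 1-{[tert-butyl(dimethyl)silyl]oxymethyl}-4-exo-[(2R,4R)-4-acetoxy-6-methylhept-5-en-2-yl]-8-oxabicyclo[3.2.1]oct-6-en-3-one (bridgeheads and ring position 4 as in 11)
Conditions: SmI2, THF/MeOH, −78 °C
Reagents that add atoms: none
Why: Samarium diiodide reduction of an α-heteroatom-substituted ketone: the ketyl expels the oxazolidinone anion and the samarium enolate is protonated at C9; the ether bridge survives because the C10–O bond lies in the nodal plane of the enolate, and C7 is not touched.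

**Step 7**
Reactants: 12 ketone
Product: 14 1-{[tert-butyl(dimethyl)silyl]oxymethyl}-4-exo-[(2R,4R)-4-acetoxy-6-methylhept-5-en-2-yl]-8-oxabicyclo[3.2.1]oct-6-ene, via tosylhydrazone 13 (not isolated)
Conditions: TsNHNH2, EtOH, 60 °C; then catecholborane, CHCl3, 0 °C; then NaOAc·3H2O, reflux
Reagents that add atoms: none
Why: Caglioti-type deoxygenation: the tosylhydrazone is reduced by catecholborane and the resulting diazene loses nitrogen on warming with acetate, so C8 becomes CH2 without strong base, without alkene migration and without epimerising C7.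

**Step 8**
Reactants: 14 bicyclic alkene; 15 trimethyl(prop-1-yn-1-yl)silane
Product: 17 exo-fused tricyclic enone (target numbering: 6,10-epoxy-bridged; C2 ketone; C3 trimethylsilyl; C3=C4; 4-methyl; 18-OTBS; 13-OAc; H-1 and H-5 cis and anti to the bridge oxygen), via alkyne–dicobalt complex 16 (not isolated)
Conditions: Co2(CO)8, CH2Cl2, rt; then 14, NMO, CH2Cl2, 0 °C → rt
Reagents that add atoms: dicobalt octacarbonyl (CO source), [Co].[Co].[C-]#[O+].[C-]#[O+].[C-]#[O+].[C-]#[O+].[C-]#[O+].[C-]#[O+].[C-]#[O+].[C-]#[O+]
Why: Intermolecular Pauson–Khand (2+2+1) reaction of a strained bicyclic alkene: cobalt binds the exo face, which sets H-1 and H-5 cis and anti to the bridge; the bulkier silyl-bearing alkyne carbon ends next to the carbonyl and the methyl-bearing carbon should bond to C5, the alkene carbon remote from the quaternary C10, which places the carbonyl at C2 and the methyl at C4.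

**Step 9**
Reactants: 17 silyl enone
Product: 18 enone alcohol (6,10-epoxy-bridged; 18-hydroxy; 4-methyl; C3=C4; C2 ketone; 13-OAc)
Conditions: TBAF, THF, 0 °C → rt
Reagents that add atoms: none
Why: Fluoride-mediated desilylation removes both silicon groups at once: protodesilylation of the α-silyl enone (the silicon has done its work of placing the methyl on C4) and cleavage of the TBS ether.

**Step 10**
Reactants: 18 enone alcohol
Product: 20 18-iodo enone (6,10-epoxy-bridged; 4-methyl; C3=C4; C2 ketone; 13-OAc), via primary triflate 19 (not isolated)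
Conditions: Tf2O, pyridine, CH2Cl2, −20 °C; then Bu4NI, 40 °C
Reagents that add atoms: tetrabutylammonium iodide, CCCC[N+](CCCC)(CCCC)CCCC.[I-]
Why: Triflation of the only free hydroxyl followed by SN2 displacement with iodide; the neopentyl-type centre is slow but the triflate is reactive enough, and no tertiary or allylic alcohol is present yet.

**Step 11**
Reactants: 20 iodo enone
Product: 21 3,4-epoxy ketone (epoxide oxygen syn to H-1/H-5)
Conditions: t-BuOOH, DBU, CH2Cl2, 0 °C → rt
Reagents that add atoms: tert-butyl hydroperoxide, CC(C)(C)OO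
Why: Weitz–Scheffer nucleophilic epoxidation: the peroxide adds to C4 from the convex face of the cis-fused cyclopentenone (the side of H-1/H-5, away from the bridgeheads), which sets the C4–O bond; the anhydrous amine base should spare the acetate.

**Step 12**
Reactants: 21 epoxy ketone
Product: 22 18-iodo-6,10-epoxy-bridged tertiary allylic alcohol (4-hydroxy-4-methyl, C2=C3, 13-OAc)
Conditions: N2H4·H2O, AcOH, MeOH, 0 °C → rt
Reagents that add atoms: none
Why: Wharton transposition: the epoxy hydrazone opens to an allylic diazene that loses nitrogen, giving the C2=C3 alkene and the tertiary C4 alcohol with its C–O bond retained; the acetic acid buffer and short time should prevent hydrazinolysis of the acetate.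

**Step 13**
Reactants: 22 β-iodo ether
Product: 23 target CNP0209568.2, (1S,4S,5R,6S,7R)-4,6-dihydroxy-4-methyl-10-methylidene-7-[(2R,4R)-4-acetoxy-6-methylhept-5-en-2-yl]bicyclo[5.3.0]dec-2-ene (target numbering)
Conditions: Zn dust (activated), NH4Cl, EtOH, 70 °C
Reagents that add atoms: none
Why: Boord-type (Bernet–Vasella) reductive fragmentation of a β-iodo ether: zinc inserts into the C18–I bond and the alkylzinc expels the C6 alkoxide across C10–O, which forms the C10=C18 methylidene and frees the C6 hydroxyl with its configuration intact; acetate, tertiary allylic alcohol and alkenes are inert to zinc.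

**Compound list**

1 | furfuryl alcohol (furan-2-ylmethanol) | OCc1ccco1 | starting material
2 | tert-butyl(furan-2-ylmethoxy)dimethylsilane | CC(C)(C)[Si](C)(C)OCc1ccco1 | intermediate
3 | 3-(propa-1,2-dien-1-yl)-1,3-oxazolidin-2-one | C=C=CN1CCOC1=O | starting material
4 | nitrogen-stabilised oxyallyl cation (2-oxido-1-(2-oxooxazolidin-3-yl)allyl cation, formed in situ) | C=C([O-])C=[N+]1CCOC1=O | intermediate
5 | (1S,2R,5S)-1-{[tert-butyl(dimethyl)silyl]oxymethyl}-2-endo-(2-oxo-1,3-oxazolidin-3-yl)-8-oxabicyclo[3.2.1]oct-6-en-3-one | CC(C)(C)[Si](C)(C)OC[C@@]12[C@@H](N3CCOC3=O)C(=O)C[C@H](O2)C=C1 | intermediate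
6 | C3=C4 trimethylsilyl enol ether of 5 | CC(C)(C)[Si](C)(C)OC[C@@]12[C@@H](N3CCOC3=O)C(O[Si](C)(C)C)=C[C@H](O2)C=C1 | intermediate
7 | (E)-but-2-enal (crotonaldehyde) | C/C=C/C=O | starting material
8 | 4-exo-[(2R)-4-oxobutan-2-yl] derivative of 5 | CC(C)(C)[Si](C)(C)OC[C@@]12[C@@H](N3CCOC3=O)C(=O)[C@H]([C@H](C)CC=O)[C@H](O2)C=C1 | intermediate
9 | (2-methylprop-1-en-1-yl)magnesium bromide | CC(C)=C[Mg]Br | starting material
10 | alkenylzinc alkoxide of the 4-exo-[(2R,4R)-4-hydroxy-6-methylhept-5-en-2-yl] derivative of 5 (formed in situ) | CC(C)(C)[Si](C)(C)OC[C@@]12[C@@H](N3CCOC3=O)C(=O)[C@H]([C@H](C)C[C@H](C=C(C)C)O[Zn]C=C(C)C)[C@H](O2)C=C1 | intermediate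
11 | 4-exo-[(2R,4R)-4-acetoxy-6-methylhept-5-en-2-yl] derivative of 5 | CC(C)(C)[Si](C)(C)OC[C@@]12[C@@H](N3CCOC3=O)C(=O)[C@H]([C@H](C)C[C@H](C=C(C)C)OC(C)=O)[C@H](O2)C=C1 | intermediate
12 | 1-{[tert-butyl(dimethyl)silyl]oxymethyl}-4-exo-[(2R,4R)-4-acetoxy-6-methylhept-5-en-2-yl]-8-oxabicyclo[3.2.1]oct-6-en-3-one | CC(C)(C)[Si](C)(C)OC[C@@]12CC(=O)[C@H]([C@H](C)C[C@H](C=C(C)C)OC(C)=O)[C@H](O2)C=C1 | intermediate
13 | 4-methylbenzenesulfonylhydrazone of 12 (formed in situ) | CC(C)(C)[Si](C)(C)OC[C@@]12CC(=NNS(=O)(=O)c3ccc(C)cc3)[C@H]([C@H](C)C[C@H](C=C(C)C)OC(C)=O)[C@H](O2)C=C1 | intermediate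
14 | 1-{[tert-butyl(dimethyl)silyl]oxymethyl}-4-exo-[(2R,4R)-4-acetoxy-6-methylhept-5-en-2-yl]-8-oxabicyclo[3.2.1]oct-6-ene | CC(C)(C)[Si](C)(C)OC[C@@]12CC[C@H]([C@H](C)C[C@H](C=C(C)C)OC(C)=O)[C@H](O2)C=C1 | intermediate
15 | trimethyl(prop-1-yn-1-yl)silane | CC#C[Si](C)(C)C | starting material
16 | hexacarbonyl[μ-trimethyl(prop-1-yn-1-yl)silane]dicobalt (formed in situ) | CC12C3([Si](C)(C)C)[Co]1(=C=O)(=C=O)(=C=O)[Co]23(=C=O)(=C=O)=C=O | intermediate
17 | exo-fused tricyclic enone: 6,10-epoxy-bridged, C2 ketone, 3-trimethylsilyl, C3=C4, 4-methyl, 18-OTBS, 13-OAc | CC(C)(C)[Si](C)(C)OC[C@@]13CC[C@H]([C@H](C)C[C@H](C=C(C)C)OC(C)=O)[C@H](O3)[C@H]2[C@@H]1C(=O)C([Si](C)(C)C)=C2C | intermediate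
18 | enone alcohol: 6,10-epoxy-bridged, 18-hydroxy, 4-methyl, C3=C4, C2 ketone, 13-OAc | OC[C@@]13CC[C@H]([C@H](C)C[C@H](C=C(C)C)OC(C)=O)[C@H](O3)[C@H]2[C@@H]1C(=O)C=C2C | intermediate
19 | 18-trifluoromethanesulfonate of 18 (formed in situ) | FC(F)(F)S(=O)(=O)OC[C@@]13CC[C@H]([C@H](C)C[C@H](C=C(C)C)OC(C)=O)[C@H](O3)[C@H]2[C@@H]1C(=O)C=C2C | intermediate
20 | 18-iodo enone: 6,10-epoxy-bridged, 4-methyl, C3=C4, C2 ketone, 13-OAc | IC[C@@]13CC[C@H]([C@H](C)C[C@H](C=C(C)C)OC(C)=O)[C@H](O3)[C@H]2[C@@H]1C(=O)C=C2C | intermediate
21 | 3,4-epoxy ketone of 20 (epoxide oxygen syn to H-1/H-5) | IC[C@@]13CC[C@H]([C@H](C)C[C@H](C=C(C)C)OC(C)=O)[C@H](O3)[C@H]2[C@@H]1C(=O)[C@@H]4O[C@@]42C | intermediate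
22 | 18-iodo-6,10-epoxy-bridged allylic alcohol: 4-hydroxy-4-methyl, C2=C3, 13-OAc | IC[C@@]13CC[C@H]([C@H](C)C[C@H](C=C(C)C)OC(C)=O)[C@H](O3)[C@H]2[C@@H]1C=C[C@]2(C)O | intermediate
23 | CNP0209568.2, (1S,4S,5R,6S,7R)-4,6-dihydroxy-4-methyl-10-methylidene-7-[(2R,4R)-4-acetoxy-6-methylhept-5-en-2-yl]bicyclo[5.3.0]dec-2-ene (target numbering) | C=C1CC[C@H]([C@H](C)C[C@H](C=C(C)C)OC(C)=O)[C@H](O)[C@H]2[C@@H]1C=C[C@]2(C)O | target

**Step count and risks**

Total step count: 13. Longest linear sequence: 13 steps (1 → 23); all other building blocks (3, 7, 9, 15) are commercial.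

Steps most likely to fail:

Step 8 (Pauson–Khand). What may go wrong: the cobalt complex of the internal silylalkyne may insert the bicyclic alkene too slowly, so that the complex decomposes, or with incomplete control over which alkene carbon ends next to the carbonyl. Fallback (sets out from 14, returns at 18): the reaction is run with the hexacarbonyldicobalt complex of ethyne (Co2(CO)8, acetylene, then NMO), which inserts strained alkenes far more readily, and should give the unsubstituted exo-fused cyclopentenone F1. The C4 methyl is then brought in by conjugate addition of lithium dimethylcuprate with TMSCl trapping (THF, −78 °C) to give the 4-methyl trimethylsilyl enol ether F2. Saegusa–Ito dehydrogenation (Pd(OAc)2, MeCN) restores the enone as the 4-methyl enone silyl ether F3, and TBAF (O-desilylation only) gives 18.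

Step 4 (Mukaiyama–Michael). What may go wrong: the hindered trisubstituted enol silane may add too slowly to the catalyst-bound iminium ion, so that hydrolysis of 6 back to 5 and loss of facial control at C11 take over. Fallback (sets out from 5, returns at 8): the lithium enolate of 5 (LDA, THF, −78 °C, C7 side as in step 3) is added to crotonaldehyde pre-complexed with aluminium tris(2,6-diphenylphenoxide), whose bulk blocks 1,2-attack and enforces conjugate addition of the metal enolate. C7 is again set by exo attack and C11 by the substrate through the closed transition state, with the C11 epimers separated at 8; this fallback makes no new isolated compound (F0).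

Step 3 (regioselective enolisation). What may go wrong: deprotonation at the wrong α-carbon, since the C9–H next to the carbamate nitrogen is the more acidic and may be removed through coordination of the base to the oxazolidinone carbonyl. Fallback (sets out from 5, returns at 12): the oxazolidinone is removed first with SmI2 (THF/MeOH, −78 °C) to give the nitrogen-free ketone F4. Its two α-methylenes are then differentiated by reagent control with a C2-symmetric chiral lithium amide (lithium bis[(R)-1-phenylethyl]amide, LiCl, TMSCl in situ, THF, −100 °C), the base used to desymmetrise the parent meso ketone, to give the C7-side enol silane F5. The conditions of step 4 applied to F5 give the keto aldehyde F6, and the conditions of step 5 applied to F6 give 12 directly.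

**Further compounds**

F1 | step 8 | unsubstituted exo-fused cyclopentenone (6,10-epoxy-bridged, C2 ketone, C3=C4, 18-OTBS, 13-OAc) | CC(C)(C)[Si](C)(C)OC[C@@]13CC[C@H]([C@H](C)C[C@H](C=C(C)C)OC(C)=O)[C@H](O3)[C@H]2[C@@H]1C(=O)C=C2
F2 | step 8 | 4-methyl C2 trimethylsilyl enol ether (C2=C3; methyl added on the H-1/H-5 face) | CC(C)(C)[Si](C)(C)OC[C@@]13CC[C@H]([C@H](C)C[C@H](C=C(C)C)OC(C)=O)[C@H](O3)[C@H]2[C@@H]1C(O[Si](C)(C)C)=C[C@@H]2C
F3 | step 8 | 4-methyl enone silyl ether (18-O-TBS ether of 18) | CC(C)(C)[Si](C)(C)OC[C@@]13CC[C@H]([C@H](C)C[C@H](C=C(C)C)OC(C)=O)[C@H](O3)[C@H]2[C@@H]1C(=O)C=C2C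
F0 | step 4 | none | none
F4 | step 3 | nitrogen-free ketone, 1-{[tert-butyl(dimethyl)silyl]oxymethyl}-8-oxabicyclo[3.2.1]oct-6-en-3-one (bridgeheads as in 5) | CC(C)(C)[Si](C)(C)OC[C@@]12CC(=O)C[C@H](O2)C=C1
F5 | step 3 | C3=C4 trimethylsilyl enol ether of F4 (double bond towards the H-bearing bridgehead) | CC(C)(C)[Si](C)(C)OC[C@@]12CC(O[Si](C)(C)C)=C[C@H](O2)C=C1
F6 | step 3 | 4-exo-[(2R)-4-oxobutan-2-yl] derivative of F4 | CC(C)(C)[Si](C)(C)OC[C@@]12CC(=O)[C@H]([C@H](C)CC=O)[C@H](O2)C=C1
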